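All runs are calculated on assumed constants; scatter was added.

**One step.** In a one-step world, substrate turns to product with a single lifetime (pseudo-first-order), and that lifetime shortens in proportion to enzyme. Fed steadily, such substrate stands at the lifetime divided by the dosing time, as a fraction of the charge. In a batch it falls by a factor of e per lifetime.

| flask | substrate | enzyme | remark | time |
|---|---|---|---|---|
| theta | 0.017 M (fed, over 5.0 h) | 0.18 µM | run made earlier |  |
| delta | 0.017 M (fed, over 5.0 h) | 0.24 µM | run made earlier |  |
| Saturday's | 0.012 M | 0.12 µM | everything together at the start | 5.0 h |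
| Tuesday's | 0.017 M (fed, over 5.0 h) | 0.12 µM |  | 5.0 h |

| run | time / h | product / % |
|---|---|---|
| theta | 0.250 | 0 |
| theta | 0.333 | 6 |
| theta | 0.500 | 10 |
| theta | 0.833 | 9 |
| theta | 1.33 | 19 |
| theta | 2.00 | 32 |
| theta | 3.00 | 51 |
| delta | 0.167 | 1 |
| delta | 0.500 | 6 |
| delta | 0.833 | 14 |
| delta | 1.33 | 20 |
| delta | 2.00 | 34 |
| delta | 2.50 | 45 |
| delta | 3.00 | 57 |

(scatter of a reading: 2 percentage points)

- the numbers in the tables scatter by 2 percentage points (one standard deviation)
- percentages count the whole charge, also what has not yet gone in

- which of the two ends with the higher amount of product, in percent of the substrate charged ("neither" if they lie within 2 percentage points) (Saturday's / Tuesday's / neither)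
- product at the end, in percent of the substrate charged, Saturday's
- product at the end, in percent of the substrate charged, Tuesday's

**The number.** In that world, charge fed minus product gives the standing fraction. Over the 2.00 h and 3.00 h readings it averages 8.50 % in theta and 4.50 % in delta. Its reciprocal counts the lifetimes in the dosing time: 11.8 in theta and 22.2 in delta. Averaged per enzyme and scaled to Tuesday's enzyme, the lifetimes contained in the time, N, come to 9.48, a reading that carries the scatter.

**Reading off.** Saturday's and Tuesday's share enzyme and time, hence N. This reckoning leaves 10.5 % standing in Tuesday's, so 89.5 % product. Saturday's keeps 0.00764 % in this reckoning, which puts its product higher.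

**One enough?** Delta's count exceeds theta's by a factor of 1.88, while its enzyme rises by 1.33, so on these readings proportion holds loosely. Saturday's also opens with 8.30 times the substrate standing in theta, so N is carried beyond its readings there. The thing to watch is whether lost substrate reappears as product.

**The forecast.** It names Saturday's, with 99 % for Saturday's and 85 % for Tuesday's, a figure below this reckoning. Of Saturday's it says “it is essentially complete”.

**The flask.** The outcome is neither: Saturday's gives 81.3 %, 18 percentage points under the forecast, and Tuesday's gives 80.7 %.

    complex → enzyme + product (k = 40500 h⁻¹)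
    2 substrate → homo dimer (k = 11.4 M⁻¹ h⁻¹)
    substrate + enzyme ⇌ complex (K = 1550 M⁻¹, k = 13500 M⁻¹ s⁻¹)

Saturday's ends with 0 % substrate, but 18.7 % of its charge stands as homo dimer, against 3.21 % in Tuesday's. The reciprocal of N gave 10.5 % for Tuesday's, which holds 16.1 % substrate. With 2.0 × 10⁻⁷ M of enzyme in Tuesday's recipe, N becomes 15.8, whose reciprocal is 6.33 %, and that neighbour flask ends with substrate at 6.21 %.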